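**Retrosynthetic overview**

1. Numbering used here: enone ring C1 (C=O), C2 (carries the propanoic acid arm, whose α-carbon is Cα), C3 (carries the quaternary carbon C1' of the trimethylcyclohexyl ring), C4, C5, C6 (carries CH2O).
2. Late stage: formate ⇐ primary alcohol; saturated trimethylcyclohexyl ring and free alcohol ⇐ one hydrogenation of a cyclohexenyl, O-benzyl enone acid.
3. Key disconnection C2=C3: enone acid ⇐ acyclic ethyl (E)-2-methyl-4-oxo-2-enoate with a tethered tert-alkyl ketone, by copper hydride reductive aldol ring closure, lactonisation and E1cB opening in one flask (also sets Cα). It is possible because the carboxyl group, Cα, C2 and C3 can close a five-membered lactone on the enone ring, the C1 ketone beside C2 places the enolate at C2 and later acidifies C2–H, and the C3 ketone has no α-hydrogen on its quaternary side.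
4. Acyclic precursor ⇐ Nozaki–Hiyama–Kishi coupling and oxidation (C1–C2) ⇐ keto aldehyde ⇐ organocatalytic Michael addition (C5–C6, sets C6) of 3-(benzyloxy)propanal to a vinyl ketone.
5. Vinyl ketone ⇐ [2,3]-Wittig rearrangement of the allyl ether of (S)-isophorol (C–O chirality passed to quaternary C1') ⇐ isophorone. Ring order: the isophorone carbocycle is bought, the enone ring is closed in step 8, the lactone ring is temporary.

Key step: step 8

Assumption: the ligand antipode written for step 8 is taken to deliver hydride to the face that gives the (R) side-chain centre (the other antipode is used if a pilot run shows the opposite sense), and ethyl (E)-3-iodo-2-methylacrylate is treated as a purchased building block.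

**Route**

Step 1
Reactants: 1 isophorone (3,5,5-trimethylcyclohex-2-en-1-one)
Product: 2 (S)-3,5,5-trimethylcyclohex-2-en-1-ol
Conditions: (R)-Me-CBS oxazaborolidine [(R)-1-methyl-3,3-diphenyltetrahydro-1H,3H-pyrrolo[1,2-c][1,3,2]oxazaborole] (10 mol %), BH3·SMe2, THF, −20 °C; then MeOH, aq. NH4Cl
Reagents that add atoms: none
Why: Corey–Bakshi–Shibata reduction, in which the oxazaborolidine binds the ketone with the alkenyl arm as the large group and delivers hydride 1,2 to one face, so the (R)-catalyst should give the (S)-allylic alcohol.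

Step 2
Reactants: 2 (S)-3,5,5-trimethylcyclohex-2-en-1-ol
Product: 3 (S)-3-(allyloxy)-1,5,5-trimethylcyclohex-1-ene
Conditions: NaH, allyl bromide, THF–DMF, 0 °C to rt
Reagents that add atoms: allyl bromide, C=CCBr
Why: Williamson ether synthesis at the alkoxide oxygen, which leaves the carbinol centre untouched.

Step 3
Reactants: 3 (S)-3-(allyloxy)-1,5,5-trimethylcyclohex-1-ene
Product: 4 1-[(R)-1,5,5-trimethylcyclohex-2-en-1-yl]prop-2-en-1-ol (either carbinol epimer)
Conditions: n-BuLi, THF, −78 to −20 °C; then H2O
Reagents that add atoms: none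
Why: [2,3]-Wittig rearrangement, in which the less substituted O–CH2 of the allyl group is lithiated and the carbanion bonds to the methyl-bearing alkene carbon on the face that carried the oxygen through a five-membered envelope, so the carbinol chirality is passed suprafacially to the new quaternary carbon while the new carbinol centre is of no consequence.

Step 4
Reactants: 4 1-[(R)-1,5,5-trimethylcyclohex-2-en-1-yl]prop-2-en-1-ol
Product: 5 1-[(R)-1,5,5-trimethylcyclohex-2-en-1-yl]prop-2-en-1-one
Conditions: Dess–Martin periodinane, CH2Cl2, 0 °C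
Reagents that add atoms: none
Why: Dess–Martin oxidation of the secondary allylic alcohol under neutral conditions removes the uncontrolled carbinol centre and gives a vinyl ketone that has no α-hydrogen on its quaternary side.

Step 5
Reactants: 5 1-[(R)-1,5,5-trimethylcyclohex-2-en-1-yl]prop-2-en-1-one; 6 3-(benzyloxy)propanal
Product: 7 (S)-2-[(benzyloxy)methyl]-5-oxo-5-[(R)-1,5,5-trimethylcyclohex-2-en-1-yl]pentanal
Conditions: (S)-2-(methoxydiphenylmethyl)pyrrolidine (10 mol %), ethyl 3,4-dihydroxybenzoate (20 mol %), neat, 4 °C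
Reagents that add atoms: none
Why: Enamine-catalysed Michael addition of an aldehyde to a vinyl ketone, in which the (E)-enamine of 6 is shielded on one face by the methoxydiphenylmethyl group and adds through the open face, which should set the (S) centre bearing the benzyloxymethyl group.

Step 6
Reactants: 7 (S)-2-[(benzyloxy)methyl]-5-oxo-5-[(R)-1,5,5-trimethylcyclohex-2-en-1-yl]pentanal; 8 ethyl (E)-3-iodo-2-methylprop-2-enoate
Product: 9 ethyl (2E,5S)-5-[(benzyloxy)methyl]-4-hydroxy-2-methyl-8-oxo-8-[(R)-1,5,5-trimethylcyclohex-2-en-1-yl]oct-2-enoate (both C4 epimers)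
Conditions: CrCl2 (4 equiv), NiCl2 (2 mol %), DMSO, rt; then H2O
Reagents that add atoms: none
Why: Nozaki–Hiyama–Kishi coupling, in which the alkenylchromium species formed with retention of the (E) geometry adds only to the aldehyde under non-basic conditions, so the α-centre and the hindered ketone stay untouched and the new carbinol centre (both epimers) is removed in step 7.

Step 7
Reactants: 9 ethyl (2E,5S)-5-[(benzyloxy)methyl]-4-hydroxy-2-methyl-8-oxo-8-[(R)-1,5,5-trimethylcyclohex-2-en-1-yl]oct-2-enoate
Product: 10 ethyl (2E,5S)-5-[(benzyloxy)methyl]-2-methyl-4,8-dioxo-8-[(R)-1,5,5-trimethylcyclohex-2-en-1-yl]oct-2-enoate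
Conditions: Dess–Martin periodinane, CH2Cl2, 0 °C to rt
Reagents that add atoms: none
Why: Dess–Martin oxidation of the allylic alcohol under neutral conditions should give the 4-oxo-2-enoate without enolising the adjacent stereocentre.

Step 8
Reactants: 10 ethyl (2E,5S)-5-[(benzyloxy)methyl]-2-methyl-4,8-dioxo-8-[(R)-1,5,5-trimethylcyclohex-2-en-1-yl]oct-2-enoate
Product: 13 (R)-2-[(S)-5-[(benzyloxy)methyl]-6-oxo-2-[(R)-1,5,5-trimethylcyclohex-2-en-1-yl]cyclohex-1-en-1-yl]propanoic acid, via copper enolate 11 (not isolated), via keto lactone 12 (not isolated)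
Conditions: Cu(OAc)2·H2O (5 mol %), (R)-1-[(S)-2-(diphenylphosphino)ferrocenyl]ethyldi-tert-butylphosphine (5 mol %), HSiMe(OEt)2 (2 equiv), toluene, 0 °C to rt; then DBU (2 equiv), 0 °C; aq. citric acid
Reagents that add atoms: none
Why: Proposed new method: the monovalent copper hydride carrying the chiral bisphosphine delivers hydride to the alkene carbon β to the C1 ketone, the (Z)-copper enolate 11 closes the enone ring at C2–C3 by aldol addition to the tert-alkyl ketone with the tertiary alkoxide acylating itself on the cis ethyl ester to give lactone 12 (ethoxide passes to silicon and the hydride is regenerated), and DBU then removes the C2 proton and expels the carboxylate from C3 in an E1cB elimination that places the double bond at C2=C3 and frees the acid. The closest known reactions are the copper hydride-catalysed enantioselective intramolecular reductive aldol cyclisation of β,β-disubstituted enones onto tethered ketones and copper-catalysed reductive aldol–lactonisation, and what is new is the ester-bearing β-carbon, the tert-alkyl ketone acceptor and the lactone-opening elimination in the same flask. The carbocycle closes in the 6-(enolendo)-exo-trig mode through a chair that holds the tert-alkyl group and the benzyloxymethyl group equatorial, and the lactone closes 5-exo-trig and is opened again in the DBU stage. The side-chain stereocentre is set by the ligand on copper during hydride transfer to the (E)-alkene, the two ring centres made at C2 and C3 are erased by the elimination, and the centre at C6 is carried through unchanged. The step needs hydride to go β to the ketone and not β to the ester, an enolate only on the C2 side, and no reduction of the hindered ketone or the ring alkene, which the substrate secures because the ketone is the stronger acceptor and binding site, conjugate reduction can place the enolate only at C2, and the tert-alkyl ketone and the unactivated alkene are inert to the catalyst. Epimerisation or loss of benzyloxide at C6 should not intrude because no free base is present in the copper stage and the anti-periplanar β-acyloxy elimination at C2 is far faster than enolisation towards C6.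

Step 9
Reactants: 13 (R)-2-[(S)-5-[(benzyloxy)methyl]-6-oxo-2-[(R)-1,5,5-trimethylcyclohex-2-en-1-yl]cyclohex-1-en-1-yl]propanoic acid
Product: 14 (R)-2-[(S)-5-(hydroxymethyl)-6-oxo-2-[(S)-1,3,3-trimethylcyclohexyl]cyclohex-1-en-1-yl]propanoic acid
Conditions: H2 (1 atm), Pd/C (10 wt %), EtOAc, rt
Reagents that add atoms: none
Why: Heterogeneous hydrogenation saturates the cis-disubstituted ring alkene and cleaves the benzyl ether by hydrogenolysis, while the tetrasubstituted enone flanked by a tert-alkyl group should not reach the catalyst surface, and no stereocentre is made.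

Step 10
Reactants: 14 (R)-2-[(S)-5-(hydroxymethyl)-6-oxo-2-[(S)-1,3,3-trimethylcyclohexyl]cyclohex-1-en-1-yl]propanoic acid
Product: 15 (R)-2-[(S)-5-[(formyloxy)methyl]-6-oxo-2-[(S)-1,3,3-trimethylcyclohexyl]cyclohex-1-en-1-yl]propanoic acid
Conditions: HCO2CH2CF3 (10 equiv), THF, 50 °C
Reagents that add atoms: 2,2,2-trifluoroethyl formate, O=COCC(F)(F)F
Why: O-Formylation by acyl transfer from an activated formate under neutral conditions should acylate the primary alcohol only and avoids the base that would eliminate the β-formyloxy ketone or epimerise its α-centre.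

**Compound list**

1 | isophorone (3,5,5-trimethylcyclohex-2-en-1-one) | CC1=CC(=O)CC(C)(C)C1 | starting material
2 | (S)-3,5,5-trimethylcyclohex-2-en-1-ol | O[C@@H]1C=C(C)CC(C)(C)C1 | intermediate
3 | (S)-3-(allyloxy)-1,5,5-trimethylcyclohex-1-ene | C=CCO[C@@H]1C=C(C)CC(C)(C)C1 | intermediate
4 | 1-[(R)-1,5,5-trimethylcyclohex-2-en-1-yl]prop-2-en-1-ol (carbinol centre not defined) | C=CC(O)[C@@]1(C)C=CCC(C)(C)C1 | intermediate
5 | 1-[(R)-1,5,5-trimethylcyclohex-2-en-1-yl]prop-2-en-1-one | C=CC(=O)[C@@]1(C)C=CCC(C)(C)C1 | intermediate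
6 | 3-(benzyloxy)propanal | O=CCCOCc1ccccc1 | starting material
7 | (S)-2-[(benzyloxy)methyl]-5-oxo-5-[(R)-1,5,5-trimethylcyclohex-2-en-1-yl]pentanal | O=C[C@H](COCc1ccccc1)CCC(=O)[C@@]1(C)C=CCC(C)(C)C1 | intermediate
8 | ethyl (E)-3-iodo-2-methylprop-2-enoate | CCOC(=O)/C(C)=C/I | starting material
9 | ethyl (2E,5S)-5-[(benzyloxy)methyl]-4-hydroxy-2-methyl-8-oxo-8-[(R)-1,5,5-trimethylcyclohex-2-en-1-yl]oct-2-enoate (C4 not defined) | CCOC(=O)/C(C)=C/C(O)[C@H](COCc1ccccc1)CCC(=O)[C@@]1(C)C=CCC(C)(C)C1 | intermediate
10 | ethyl (2E,5S)-5-[(benzyloxy)methyl]-2-methyl-4,8-dioxo-8-[(R)-1,5,5-trimethylcyclohex-2-en-1-yl]oct-2-enoate | CCOC(=O)/C(C)=C/C(=O)[C@H](COCc1ccccc1)CCC(=O)[C@@]1(C)C=CCC(C)(C)C1 | intermediate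
11 | copper (Z)-enolate of ethyl (2R,5S)-5-[(benzyloxy)methyl]-2-methyl-4,8-dioxo-8-[(R)-1,5,5-trimethylcyclohex-2-en-1-yl]octanoate, bisphosphine on copper not drawn | CCOC(=O)[C@H](C)/C=C(\O[Cu])[C@H](COCc1ccccc1)CCC(=O)[C@@]1(C)C=CCC(C)(C)C1 | intermediate
12 | (3R,3aS,5S,7aS)-5-[(benzyloxy)methyl]-3-methyl-7a-[(R)-1,5,5-trimethylcyclohex-2-en-1-yl]hexahydro-1-benzofuran-2,4-dione (cis-fused keto lactone, drawn as the diastereomer expected from the chair closure) | C[C@H]1C(=O)O[C@@]2([C@@]3(C)C=CCC(C)(C)C3)CC[C@@H](COCc3ccccc3)C(=O)[C@@H]12 | intermediate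
13 | (R)-2-[(S)-5-[(benzyloxy)methyl]-6-oxo-2-[(R)-1,5,5-trimethylcyclohex-2-en-1-yl]cyclohex-1-en-1-yl]propanoic acid | C[C@@H](C(=O)O)C1=C([C@@]2(C)C=CCC(C)(C)C2)CC[C@@H](COCc2ccccc2)C1=O | intermediate
14 | (R)-2-[(S)-5-(hydroxymethyl)-6-oxo-2-[(S)-1,3,3-trimethylcyclohexyl]cyclohex-1-en-1-yl]propanoic acid | C[C@@H](C(=O)O)C1=C([C@@]2(C)CCCC(C)(C)C2)CC[C@@H](CO)C1=O | intermediate
15 | (R)-2-[(S)-5-[(formyloxy)methyl]-6-oxo-2-[(S)-1,3,3-trimethylcyclohexyl]cyclohex-1-en-1-yl]propanoic acid | C[C@@H](C(=O)O)C1=C([C@@]2(C)CCCC(C)(C)C2)CC[C@@H](COC=O)C1=O | target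

**Step count and risks**

Total step count: 10. Longest linear sequence: 10 steps (from isophorone; compounds 6 and 8 are bought).

Steps most likely to fail:

1. Step 8 (proposed new method). The copper enolate may be silylated by the silane before it can add to the hindered tert-alkyl ketone, so that ring closure stalls; misdirected hydride delivery β to the ester and slow deprotonation at the congested C2 in the DBU stage are lesser concerns. The fallback sets out from 10 and separates the events with known chemistry. The same copper hydride system is run as a plain asymmetric 1,4-hydrosilylation, which is established for β,β-disubstituted enones, and the regiodefined enol ether ethyl (2R,3Z,5S)-5-[(benzyloxy)methyl]-4-{[diethoxy(methyl)silyl]oxy}-2-methyl-8-oxo-8-[(R)-1,5,5-trimethylcyclohex-2-en-1-yl]oct-3-enoate F1 is isolated. TiCl4 in CH2Cl2 at −78 °C then forces an intramolecular Mukaiyama aldol addition to the ketone through an open, Lewis acid-activated transition state, and the chlorotitanium aldolate lactonises on warming. The route is rejoined at keto lactone 12, which DBU opens to 13.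

2. Step 3. The allyl carbanion may fail to reach the methyl-bearing alkene carbon past the syn-axial ring methyl, so that [1,2]-shift or lithiation on the ring side takes over. The fallback sets out from 2. O-Alkylation with Bu3SnCH2I and KH gives tributyl{[(S)-3,5,5-trimethylcyclohex-2-en-1-yl]oxymethyl}stannane F2. Tin–lithium exchange with n-BuLi at −78 °C releases an unstabilised α-alkoxy carbanion whose only low-energy path is the Wittig–Still [2,3]-shift, which should give [(R)-1,5,5-trimethylcyclohex-2-en-1-yl]methanol F3 with the same suprafacial chirality transfer. Dess–Martin oxidation gives (R)-1,5,5-trimethylcyclohex-2-ene-1-carbaldehyde F4, and addition of CH2=CHMgBr in THF at −78 °C returns to the route at 4.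

3. Step 5. The enamine of 6 may lose benzyl alcohol by β-elimination, or the new α-centre may erode through enamine re-formation. The fallback sets out from 5 and uses auxiliary control. (S)-4-Benzyl-3-[3-(benzyloxy)propanoyl]oxazolidin-2-one F5 is made from 3-(benzyloxy)propanoic acid and (S)-4-benzyl-2-oxazolidinone through the mixed pivalic anhydride. Its chlorotitanium (Z)-enolate (TiCl4, i-Pr2NEt, CH2Cl2, −78 to 0 °C) adds to 5 on the face away from the benzyl group to give (S)-4-benzyl-3-{(S)-2-[(benzyloxy)methyl]-5-oxo-5-[(R)-1,5,5-trimethylcyclohex-2-en-1-yl]pentanoyl}oxazolidin-2-one F6. LiBH4 in THF–MeOH removes the auxiliary and reduces the ketone to (2R)-2-[(benzyloxy)methyl]-5-[(R)-1,5,5-trimethylcyclohex-2-en-1-yl]pentane-1,5-diol F7, and Dess–Martin oxidation of both hydroxyl groups returns to the route at 7.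

Further compounds
F1 | step 8 | ethyl (2R,3Z,5S)-5-[(benzyloxy)methyl]-4-{[diethoxy(methyl)silyl]oxy}-2-methyl-8-oxo-8-[(R)-1,5,5-trimethylcyclohex-2-en-1-yl]oct-3-enoate | CCOC(=O)[C@H](C)/C=C(\O[Si](C)(OCC)OCC)[C@H](COCc1ccccc1)CCC(=O)[C@@]1(C)C=CCC(C)(C)C1
F2 | step 3 | tributyl{[(S)-3,5,5-trimethylcyclohex-2-en-1-yl]oxymethyl}stannane | CCCC[Sn](CCCC)(CCCC)CO[C@@H]1C=C(C)CC(C)(C)C1
F3 | step 3 | [(R)-1,5,5-trimethylcyclohex-2-en-1-yl]methanol | OC[C@@]1(C)C=CCC(C)(C)C1
F4 | step 3 | (R)-1,5,5-trimethylcyclohex-2-ene-1-carbaldehyde | O=C[C@@]1(C)C=CCC(C)(C)C1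
F5 | step 5 | (S)-4-benzyl-3-[3-(benzyloxy)propanoyl]oxazolidin-2-one | O=C(CCOCc1ccccc1)N1[C@@H](Cc2ccccc2)COC1=O
F6 | step 5 | (S)-4-benzyl-3-{(S)-2-[(benzyloxy)methyl]-5-oxo-5-[(R)-1,5,5-trimethylcyclohex-2-en-1-yl]pentanoyl}oxazolidin-2-one | O=C([C@H](COCc1ccccc1)CCC(=O)[C@@]1(C)C=CCC(C)(C)C1)N1[C@@H](Cc2ccccc2)COC1=O
F7 | step 5 | (2R)-2-[(benzyloxy)methyl]-5-[(R)-1,5,5-trimethylcyclohex-2-en-1-yl]pentane-1,5-diol (C5 not defined) | OC[C@H](COCc1ccccc1)CCC(O)[C@@]1(C)C=CCC(C)(C)C1
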